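**Plan**
- Retrosynthesis: the acid is taken back to its methyl ester and the diene is cut at C2'–C3', leaving a C5 propynyl group and (E)-β-bromostyrene. The C5 methyl is traced through C5–CH2Br to a cyclopropane spanning C5 and C6 (cuts: C5–CH2 and C6–CH2).
- Enabling feature: C5 is a quaternary ring B carbon that is allylic to C6=C7, and C7 carries a methyl. A C7 tertiary allylic alcohol with a C5=C6 alkene can therefore pass CH2 to C5, and opening of the three-membered ring returns C6=C7.
- Further cuts: C7–CH3 and C5–alkyne lead back to a ring B 1,3-dione; then C4–CH3, C5–C6 (Claisen) and C3a–C4 (malonate Michael); the C3 ethyl and the C2=C3 alkene come from a C2 ketone.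
- Forward: ring A is the five-membered ring of a 4-silyloxycyclopentenone. It is decorated first (vinyl at C7a, methyl at C1, malonate at C3a, ethyl/alkene at C3), then ring B is closed by Claisen condensation, and the side chain is joined last.
- Stereochemistry: the single silyloxy centre relays to C7a, C1 and C3a by successive anti additions. C4 is set by axial methylation, C7 by axial methyl addition, C5 by hydroxyl-directed methylene delivery, and the diene geometry by syn hydrozirconation and stereoretentive coupling.

Key step: step 13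

Remark: the hydrindene numbering of the target (C1 CHMe, C2=C3 with ethyl on C3, C3a, C4, C5, C6=C7 with methyl on C7, C7a) is used for every intermediate, the monocyclic ones included; β is the face of the C7a hydrogen, α that of the C3a hydrogen.
Remark: dimethyl malonate is used in place of a methylmalonate so that the C4 methyl can be introduced on the closed ring, where its face is predictable; compounds 7, 8, 10, 11 and 18 are mixtures at centres or double bonds that are destroyed later.

**Route**

Step 1
Reactants: 1 (S)-4-(tert-butyldimethylsilyloxy)cyclopent-2-en-1-one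
Product: 3 (2S,3S,4S)-4-(tert-butyldimethylsilyloxy)-2-methyl-3-vinylcyclopentan-1-one, via bromomagnesium enolate 2 (not isolated)
Conditions: CH2=CHMgBr, CuBr·SMe2 (10 mol%), THF, −78 °C; then MeI, DMPU, −78 → −20 °C
Reagents that add atoms: vinylmagnesium bromide, C=C[Mg]Br; iodomethane, CI
Why: Copper-catalysed conjugate addition of the vinyl Grignard reagent should occur anti to the silyloxy group and the regiodefined enolate should be C-methylated anti to the new vinyl group (tandem 1,4-addition–enolate alkylation), which sets C7a and C1 from the one stereocentre of 1; any material that loses silanol here is simply the intermediate of step 2.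

Step 2
Reactants: 3; 4 dimethyl malonate
Product: 6 dimethyl 2-[(all-trans)-3-methyl-4-oxo-2-vinylcyclopentyl]malonate (C3a malonyl β, C7a vinyl α, C1 methyl β, ketone at C2), via enone 5 (not isolated)
Conditions: NaOMe (0.2 equiv), MeOH, 0 °C → rt
Reagents that add atoms: dimethyl malonate, COC(=O)CC(=O)OC
Why: E1cB loss of silanolate from the β-silyloxy ketone unveils the 4,5-disubstituted cyclopentenone, and Michael addition of malonate should then occur anti to the neighbouring vinyl group, setting C3a trans to C7a while the epimerisable C1 methyl settles in the all-trans arrangement.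

Step 3
Reactants: 6
Product: 7 dimethyl 2-[5-(1-hydroxyethyl)-3-methyl-4-oxo-2-vinylcyclopentyl]malonate (mixture at the two new centres)
Conditions: LiN(iPr)2 (2.2 equiv), THF, −78 °C; CH3CHO, −78 °C; aq. NH4Cl
Reagents that add atoms: acetaldehyde, CC=O
Why: The first equivalent of base masks the malonate C–H as its enolate, the second should form the kinetic ketone enolate at the unsubstituted C3 methylene and not at the methyl-bearing C1, and this enolate adds to acetaldehyde (directed aldol addition); the two new centres are removed in steps 4 and 6.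

Step 4
Reactants: 7
Product: 9 dimethyl 2-[(E)-5-ethylidene-3-methyl-4-oxo-2-vinylcyclopentyl]malonate, via mesylate 8 (not isolated)
Conditions: MsCl, Et3N, CH2Cl2, 0 °C; then DBU, rt
Reagents that add atoms: none
Why: Sulfonylation of the aldol hydroxyl and E1cB elimination (aldol dehydration) should give the exocyclic enone, in which C3 carries no hydrogen, so retro-Michael loss of the malonate is blocked.

Step 5
Reactants: 9
Product: 10 4-methylbenzenesulfonylhydrazone of 9
Conditions: TsNHNH2, MeOH, rt
Reagents that add atoms: 4-methylbenzenesulfonohydrazide, Cc1ccc(cc1)S(=O)(=O)NN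
Why: Condensation of the ketone with the sulfonyl hydrazide (hydrazone formation) should proceed at the carbonyl without touching the esters and leaves C1, C3a and C7a unchanged.

Step 6
Reactants: 10
Product: 12 dimethyl 2-[2-ethyl-4-methyl-5-vinylcyclopent-2-en-1-yl]malonate (C3a malonyl β, C7a vinyl α, C1 methyl β), via allylic diazene 11 (not isolated)
Conditions: catecholborane, CHCl3, 0 °C; then NaOAc·3H2O, reflux
Reagents that add atoms: none
Why: In this Kabalka reduction of an enone tosylhydrazone the borane reduces the C=N bond, acetate induces loss of sulfinate, and the allylic diazene expels N2 by a retro-ene hydrogen shift that places the double bond between C2 and C3 and turns the ethylidene into the C3 ethyl group; no stereocentre is touched.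

Step 7
Reactants: 12
Product: 13 dimethyl 2-[5-acetyl-2-ethyl-4-methylcyclopent-2-en-1-yl]malonate
Conditions: PdCl2 (10 mol%), CuCl, O2, DMF–H2O, rt
Reagents that add atoms: water, O
Why: Tsuji–Wacker oxidation should convert the monosubstituted vinyl group into the methyl ketone by Markovnikov hydroxypalladation, the trisubstituted ring alkene being too hindered to compete.

Step 8
Reactants: 13
Product: 14 methyl 3-ethyl-1-methyl-5,7-dioxo-3a,4,5,6,7,7a-hexahydro-1H-indene-4-carboxylate (trans-fused, 3aα-H, 7aβ-H, 1β-methyl; C4 ester α, epimerisable)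
Conditions: NaOMe, MeOH, reflux; then aq. HCl, 0 °C
Reagents that add atoms: none
Why: The methyl ketone enolate attacks one of the two equivalent malonate esters in an intramolecular Claisen condensation that closes ring B as a cyclohexane-1,3-dione and is driven by formation of the dione enolate; C7a and C4 are epimerisable and should adopt the trans ring fusion with an equatorial ester.

Step 9
Reactants: 14
Product: 15 methyl 3-ethyl-1,4-dimethyl-5,7-dioxo-3a,4,5,6,7,7a-hexahydro-1H-indene-4-carboxylate (C4 methyl β, ester α)
Conditions: LiN(iPr)2 (2.3 equiv), THF–DMPU, −78 → −40 °C; MeI, −78 °C; aq. HCl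
Reagents that add atoms: iodomethane, CI
Why: The dianion of the dione ester should alkylate at its more basic terminal carbon C4 (dianion γ-alkylation), and iodomethane approaches axially, anti to the axial C3a hydrogen, which places the new methyl on the β face and leaves the ester equatorial.

Step 10
Reactants: 15
Product: 16 methyl 3-ethyl-7-methoxy-1,4-dimethyl-5-oxo-3a,4,5,7a-tetrahydro-1H-indene-4-carboxylate
Conditions: HC(OMe)3, TsOH (cat.), MeOH, rt
Reagents that add atoms: trimethyl orthoformate, COC(OC)OC
Why: Acid-catalysed enol ether formation (vinylogous ester synthesis) should take place at the C7 carbonyl because the C5 carbonyl is shielded by the adjacent quaternary C4.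

Step 11
Reactants: 16; 17 propyne
Product: 19 methyl 3-ethyl-1,4-dimethyl-7-oxo-5-(prop-1-ynyl)-3a,4,7,7a-tetrahydro-1H-indene-4-carboxylate, via tertiary propargylic alcohol 18 (not isolated)
Conditions: propyne, n-BuLi, THF, −78 °C; CeCl3; then 16, −78 → −40 °C; then 1 M HCl, THF, 0 °C → rt
Reagents that add atoms: propyne, CC#C; water, O
Why: In this Stork–Danheiser sequence the propynylcerium reagent should add 1,2 to the vinylogous ester carbonyl in preference to the hindered ester on C4, and acid then ionises the tertiary alcohol and hydrolyses the enol ether with allylic transposition to the C5-propynyl enone.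

Step 12
Reactants: 19
Product: 20 methyl 3-ethyl-7-hydroxy-1,4,7-trimethyl-5-(prop-1-ynyl)-3a,4,7,7a-tetrahydro-1H-indene-4-carboxylate (C7 hydroxyl β, C7 methyl α)
Conditions: MeLi, CeCl3, THF, −78 °C; aq. NH4Cl
Reagents that add atoms: methyllithium, [Li]C
Why: 1,2-Addition of the methylcerium reagent to the enynone should occur by axial attack from the α face, anti to the axial C7a hydrogen and away from the C1 methyl, which gives the β-hydroxyl needed in step 13.

Step 13
Reactants: 20
Product: 21 methyl 3-ethyl-7-hydroxy-1,4,7-trimethyl-5-(prop-1-ynyl)-5,6-methano-3a,4,5,6,7,7a-hexahydro-1H-indene-4-carboxylate (cyclopropane CH2 β, syn to the hydroxyl)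
Conditions: Et2Zn, CH2I2, CH2Cl2, −10 °C → rt; aq. NH4Cl
Reagents that add atoms: diiodomethane, ICI
Why: Et2Zn deprotonates the tertiary C7 hydroxyl and the zinc alkoxide binds the iodomethylzinc carbenoid, which passes CH2 to the adjacent C5=C6 bond through the concerted butterfly transition state of a hydroxyl-directed Simmons–Smith (Furukawa) cyclopropanation of an allylic alcohol. The three-membered ring closes in one step by syn [2+1] addition, so C5–CH2 and C6–CH2 form on the same face. The configurations at C5 and C6 are dictated by the β-oriented C7 oxygen, which should deliver the methylene to the β face even though the axial C4 methyl shields it. Selectivity over the C2=C3 alkene rests on the rate acceleration by the neighbouring alkoxide, and the propynyl group is inert to the electrophilic zinc carbenoid. The C5–CH2 bond made here becomes the C5 methyl; the C6–CH2 bond and the C6 centre are given up in step 14.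

Step 14
Reactants: 21
Product: 22 methyl 5-(bromomethyl)-3-ethyl-1,4,7-trimethyl-5-(prop-1-ynyl)-3a,4,5,7a-tetrahydro-1H-indene-4-carboxylate (CH2Br β)
Conditions: MgBr2·OEt2, Et2O–PhH, 40 °C
Reagents that add atoms: magnesium bromide, Br[Mg]Br
Why: Magnesium-assisted ionisation at C7 gives a cyclopropylcarbinyl cation that bromide should open at the unhindered exocyclic CH2, the bond best aligned with the empty orbital (cyclopropylcarbinyl-to-homoallyl rearrangement), which restores C6=C7 with its methyl and leaves C5 as a quaternary centre bearing CH2Br.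

Step 15
Reactants: 22
Product: 23 methyl 3-ethyl-1,4,5,7-tetramethyl-5-(prop-1-ynyl)-3a,4,5,7a-tetrahydro-1H-indene-4-carboxylate (C5 methyl β)
Conditions: Bu3SnH (2 equiv, 0.5 M), PhSeSePh (10 mol%), Et3B, air, PhMe, 0 °C
Reagents that add atoms: none
Why: In this radical chain dehalogenation bromine abstraction gives a neopentyl-type radical that the selenol formed in situ should reduce faster than it can add back to C6, so CH2Br becomes the C5 methyl with the configuration fixed in step 13.

Step 16
Reactants: 23; 24 (E)-β-bromostyrene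
Product: 26 zyggomphic acid B methyl ester, via alkenylzirconocene chloride 25 (not isolated)
Conditions: Cp2Zr(H)Cl, THF, 50 °C; then ZnCl2, Pd(PPh3)4 (5 mol%), 24, THF, rt → 40 °C
Reagents that add atoms: (E)-β-bromostyrene, Br/C=C/c1ccccc1
Why: syn Hydrozirconation should place zirconium on the methyl-bearing alkyne carbon, remote from the quaternary C5, and Negishi coupling after transmetalation to zinc joins it to the bromostyrene with retention at both alkenes, giving the (E,E)-diene.

Step 17
Reactants: 26
Product: 27 zyggomphic acid B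
Conditions: LiSPr, HMPA, 25 → 50 °C; then aq. HCl
Reagents that add atoms: none
Why: The ester carbonyl on the quaternary C4 is out of reach of hydroxide, so the ester is cleaved by SN2 attack of thiolate on the O-methyl group (nucleophilic ester dealkylation), which should leave every stereocentre and the diene untouched.

**Compound list**
1 | (S)-4-(tert-butyldimethylsilyloxy)cyclopent-2-en-1-one | O=C1C=C[C@@H](O[Si](C)(C)C(C)(C)C)C1 | starting material
2 | bromomagnesium enolate of 4-(tert-butyldimethylsilyloxy)-3-vinylcyclopentanone (vinyl anti to silyloxy) | Br[Mg]OC1=C[C@H](C=C)[C@@H](O[Si](C)(C)C(C)(C)C)C1 | intermediate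
3 | (2S,3S,4S)-4-(tert-butyldimethylsilyloxy)-2-methyl-3-vinylcyclopentan-1-one | C[C@@H]1C(=O)C[C@H](O[Si](C)(C)C(C)(C)C)[C@H]1C=C | intermediate
4 | dimethyl malonate | COC(=O)CC(=O)OC | starting material
5 | trans-5-methyl-4-vinylcyclopent-2-en-1-one | C[C@@H]1C(=O)C=C[C@H]1C=C | intermediate
6 | dimethyl 2-[(all-trans)-3-methyl-4-oxo-2-vinylcyclopentyl]malonate | C[C@@H]1C(=O)C[C@H](C(C(=O)OC)C(=O)OC)[C@H]1C=C | intermediate
7 | dimethyl 2-[5-(1-hydroxyethyl)-3-methyl-4-oxo-2-vinylcyclopentyl]malonate (mixture at the two new centres) | C[C@@H]1C(=O)C(C(C)O)[C@H](C(C(=O)OC)C(=O)OC)[C@H]1C=C | intermediate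
8 | dimethyl 2-{3-methyl-5-[1-(methylsulfonyloxy)ethyl]-4-oxo-2-vinylcyclopentyl}malonate | C[C@@H]1C(=O)C(C(C)OS(C)(=O)=O)[C@H](C(C(=O)OC)C(=O)OC)[C@H]1C=C | intermediate
9 | dimethyl 2-[(E)-5-ethylidene-3-methyl-4-oxo-2-vinylcyclopentyl]malonate | C[C@@H]1C(=O)/C(=C/C)[C@H](C(C(=O)OC)C(=O)OC)[C@H]1C=C | intermediate
10 | 4-methylbenzenesulfonylhydrazone of 9 | C[C@@H]1C(=NNS(=O)(=O)c2ccc(C)cc2)/C(=C/C)[C@H](C(C(=O)OC)C(=O)OC)[C@H]1C=C | intermediate
11 | dimethyl 2-[4-diazenyl-5-ethylidene-3-methyl-2-vinylcyclopentyl]malonate | C[C@@H]1C(N=N)/C(=C/C)[C@H](C(C(=O)OC)C(=O)OC)[C@H]1C=C | intermediate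
12 | dimethyl 2-[2-ethyl-4-methyl-5-vinylcyclopent-2-en-1-yl]malonate (all-trans) | CCC1=C[C@@H](C)[C@H](C=C)[C@H]1C(C(=O)OC)C(=O)OC | intermediate
13 | dimethyl 2-[5-acetyl-2-ethyl-4-methylcyclopent-2-en-1-yl]malonate (all-trans) | CCC1=C[C@@H](C)[C@H](C(C)=O)[C@H]1C(C(=O)OC)C(=O)OC | intermediate
14 | methyl 3-ethyl-1-methyl-5,7-dioxo-3a,4,5,6,7,7a-hexahydro-1H-indene-4-carboxylate (trans-fused, ester α) | CCC1=C[C@@H](C)[C@@H]2C(=O)CC(=O)[C@H](C(=O)OC)[C@@H]12 | intermediate
15 | methyl 3-ethyl-1,4-dimethyl-5,7-dioxo-3a,4,5,6,7,7a-hexahydro-1H-indene-4-carboxylate (C4 methyl β) | CCC1=C[C@@H](C)[C@@H]2C(=O)CC(=O)[C@](C)(C(=O)OC)[C@@H]12 | intermediate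
16 | methyl 3-ethyl-7-methoxy-1,4-dimethyl-5-oxo-3a,4,5,7a-tetrahydro-1H-indene-4-carboxylate | CCC1=C[C@@H](C)[C@@H]2C(OC)=CC(=O)[C@](C)(C(=O)OC)[C@@H]12 | intermediate
17 | propyne | CC#C | starting material
18 | methyl 3-ethyl-5-hydroxy-7-methoxy-1,4-dimethyl-5-(prop-1-ynyl)-3a,4,5,7a-tetrahydro-1H-indene-4-carboxylate (C5 unassigned) | CCC1=C[C@@H](C)[C@@H]2C(OC)=CC(O)(C#CC)[C@](C)(C(=O)OC)[C@@H]12 | intermediate
19 | methyl 3-ethyl-1,4-dimethyl-7-oxo-5-(prop-1-ynyl)-3a,4,7,7a-tetrahydro-1H-indene-4-carboxylate | CCC1=C[C@@H](C)[C@@H]2C(=O)C=C(C#CC)[C@](C)(C(=O)OC)[C@@H]12 | intermediate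
20 | methyl 3-ethyl-7-hydroxy-1,4,7-trimethyl-5-(prop-1-ynyl)-3a,4,7,7a-tetrahydro-1H-indene-4-carboxylate (C7 hydroxyl β) | CCC1=C[C@@H](C)[C@@H]2[C@@](C)(O)C=C(C#CC)[C@](C)(C(=O)OC)[C@@H]12 | intermediate
21 | methyl 3-ethyl-7-hydroxy-1,4,7-trimethyl-5-(prop-1-ynyl)-5,6-methano-3a,4,5,6,7,7a-hexahydro-1H-indene-4-carboxylate (CH2 β) | CCC1=C[C@@H](C)[C@@H]2[C@@](C)(O)[C@H]3C[C@@]3(C#CC)[C@](C)(C(=O)OC)[C@@H]12 | intermediate
22 | methyl 5-(bromomethyl)-3-ethyl-1,4,7-trimethyl-5-(prop-1-ynyl)-3a,4,5,7a-tetrahydro-1H-indene-4-carboxylate | CCC1=C[C@@H](C)[C@@H]2C(C)=C[C@](CBr)(C#CC)[C@](C)(C(=O)OC)[C@@H]12 | intermediate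
23 | methyl 3-ethyl-1,4,5,7-tetramethyl-5-(prop-1-ynyl)-3a,4,5,7a-tetrahydro-1H-indene-4-carboxylate | CCC1=C[C@@H](C)[C@@H]2C(C)=C[C@](C)(C#CC)[C@](C)(C(=O)OC)[C@@H]12 | intermediate
24 | (E)-β-bromostyrene | Br/C=C/c1ccccc1 | starting material
25 | (E)-alkenylzirconocene chloride from 23 (zirconium on the methyl-bearing carbon) | CCC1=C[C@@H](C)[C@@H]2C(C)=C[C@](C)(/C=C(C)/[Zr](Cl)(C3C=CC=C3)C3C=CC=C3)[C@](C)(C(=O)OC)[C@@H]12 | intermediate
26 | zyggomphic acid B methyl ester | CCC1=C[C@@H](C)[C@@H]2C(C)=C[C@](C)(/C=C(C)/C=C/c3ccccc3)[C@](C)(C(=O)OC)[C@@H]12 | intermediate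
27 | zyggomphic acid B | CCC1=C[C@@H](C)[C@@H]2C(C)=C[C@](C)(/C=C(C)/C=C/c3ccccc3)[C@](C)(C(=O)O)[C@@H]12 | target

**Summary**
Total step count: 17
Longest linear sequence: 17 steps (from 1)

**Steps most likely to fail**

1. Step 13 (cyclopropanation). Methylene transfer may be slow because the alkene is conjugated to the alkyne and sits beside the quaternary C4, whose β-methyl shields the face from which CH2 must arrive; the excess carbenoid could then attack the ring A alkene. The fallback sets out from 20 and makes the C5–CH2 bond by a Still–Wittig [2,3]-sigmatropic rearrangement, which carries carbon suprafacially from the C7 oxygen to C5 and moves the double bond to C6=C7 in the same event. Alkylation of the potassium alkoxide of 20 (KH, 18-crown-6, Bu3SnCH2I, THF) gives the C7 tributylstannylmethyl ether F1. Tin–lithium exchange (n-BuLi, THF, −78 °C) triggers the rearrangement to the C5 hydroxymethyl compound F2, which is quenched cold so that the alkoxide does not attack the ester. CBr4 and PPh3 then convert F2 into bromide 22, where the route is rejoined.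

2. Step 14 (ring opening). After ionisation, bromide may attack C5 with ring enlargement, the cation may lose a proton to give dienes, or the ester may close onto the CH2. The fallback sets out from 21 and replaces the cation by a radical. Acylation with methyl chlorooxoacetate (pyridine, DMAP, CH2Cl2) gives the tertiary methyl oxalate F3. Bu3SnH and AIBN in toluene at reflux generate the C7 radical, whose cyclopropylcarbinyl opening along the exocyclic bond followed by hydrogen transfer gives 23 directly, where the route is rejoined.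

3. Step 15 (reduction of the bromide). The primary radical may close onto C6 and reopen along the ring bond, enlarging ring B to a propargylic radical before it is reduced, and stannyl radicals may add to the alkyne. The fallback sets out from 22 and avoids a free radical chain. Oxidative insertion of highly activated zinc powder (Zn, THF, reflux) gives the alkylzinc bromide F4, and protonolysis with acetic acid gives 23, where the route is rejoined.

Further compounds
F1 | step 13 | methyl 3-ethyl-1,4,7-trimethyl-5-(prop-1-ynyl)-7-[(tributylstannyl)methoxy]-3a,4,7,7a-tetrahydro-1H-indene-4-carboxylate | CCC1=C[C@@H](C)[C@@H]2[C@@](C)(OC[Sn](CCCC)(CCCC)CCCC)C=C(C#CC)[C@](C)(C(=O)OC)[C@@H]12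
F2 | step 13 | methyl 3-ethyl-5-(hydroxymethyl)-1,4,7-trimethyl-5-(prop-1-ynyl)-3a,4,5,7a-tetrahydro-1H-indene-4-carboxylate | CCC1=C[C@@H](C)[C@@H]2C(C)=C[C@](CO)(C#CC)[C@](C)(C(=O)OC)[C@@H]12
F3 | step 14 | C7 methyl oxalate of cyclopropyl carbinol 21 | CCC1=C[C@@H](C)[C@@H]2[C@@](C)(OC(=O)C(=O)OC)[C@H]3C[C@@]3(C#CC)[C@](C)(C(=O)OC)[C@@H]12
F4 | step 15 | {[3-ethyl-4-(methoxycarbonyl)-1,4,7-trimethyl-5-(prop-1-ynyl)-3a,4,5,7a-tetrahydro-1H-inden-5-yl]methyl}zinc bromide | CCC1=C[C@@H](C)[C@@H]2C(C)=C[C@](C[Zn]Br)(C#CC)[C@](C)(C(=O)OC)[C@@H]12
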